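**Assumption:** gustastatin has no stereocentre and no stereogenic double bond (it is achiral), so there is no configuration to set or protect.

## Retrosynthetic overview

1. Cut the depside at the C(aryl)–O bond rather than the acyl–O bond: keto acid 8 plus aryl boronate 13, joined by a Cu-catalysed oxidative acyloxylation (the new step).
2. Boronate 13 comes from isocoumarin 11 by sterically controlled Ir C–H borylation and then lactone methanolysis; acid 8 comes from isocoumarin 7 by hydrolysis.
3. Both Ar–CH2 bonds come from carboxylate-directed Rh(III) C–H activation/annulation of benzoic acids 6 and 10 with one sulfoxonium ylide 3.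
4. Acid 6 comes from resorcinol (Kolbe–Schmitt, selective 4-O-methylation), acid 10 from anisole (ortho-lithiation/CO2), and ylide 3 from hexanoyl chloride and trimethylsulfoxonium iodide.
5. Ring order: the only rings formed are the two transient isocoumarin lactones (steps 4 and 7), each reopened (steps 5 and 9) before the fragment union.

## Route

**Step 1**
Reactants: 1 hexanoyl chloride; 2 trimethylsulfoxonium iodide
Product: 3 1-[dimethyl(oxo)-λ6-sulfanylidene]heptan-2-one (hexanoyl sulfoxonium ylide)
Conditions: 2 (3 equiv), KOtBu (3 equiv), THF, reflux 2 h; then 1, 0 °C to rt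
Reagents that add atoms: none (both partners are numbered reactants)
Why: Acylation of dimethylsulfoxonium methylide (Corey–Chaykovsky ylide) by the acid chloride, with excess ylide acting as base, gives the stabilised β-keto sulfoxonium ylide.

**Step 2**
Reactants: 4 resorcinol
Product: 5 2,4-dihydroxybenzoic acid
Conditions: KHCO3 (5 equiv), H2O, CO2 stream, 95 °C then reflux; HCl
Reagents that add atoms: carbon dioxide, O=C=O (as KHCO3, [K+].OC(=O)[O-])
Why: Kolbe–Schmitt carboxylation; resorcinol is electron-rich enough to carboxylate in aqueous bicarbonate at C4, ortho/para to the two hydroxyls.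

**Step 3**
Reactants: 5 2,4-dihydroxybenzoic acid
Product: 6 2-hydroxy-4-methoxybenzoic acid
Conditions: Me2SO4 (1.1 equiv), aq NaOH (3 equiv), 0 to 30 °C; then aq NaOH, 80 °C, 30 min; HCl
Reagents that add atoms: dimethyl sulfate, COS(=O)(=O)OC
Why: Selective Williamson O-methylation: the 4-phenoxide (pKa about 9) is alkylated while the 2-OH, hydrogen-bonded to the carboxylate (pKa about 13), stays protonated, and the hot base cleaves any methyl ester formed.

**Step 4**
Reactants: 6 2-hydroxy-4-methoxybenzoic acid; 3 hexanoyl sulfoxonium ylide
Product: 7 8-hydroxy-6-methoxy-3-pentyl-1H-isochromen-1-one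
Conditions: [Cp*RhCl2]2 (2.5 mol %), AgSbF6 (10 mol %), NaOAc (30 mol %), HFIP, 60 °C; then TsOH (cat.), 60 °C if the open keto acid persists
Reagents that add atoms: none (DMSO and water are lost)
Why: Carboxylate-directed Rh(III) C–H activation at C6, the only free ortho position, then Rh-carbene formation from the ylide, migratory insertion, protodemetalation and cyclodehydration (C–H acylmethylation/annulation) give the 3-pentylisocoumarin with the Ar–CH2 bond in place.

**Step 5**
Reactants: 7 8-hydroxy-6-methoxy-3-pentyl-1H-isochromen-1-one
Product: 8 2-hydroxy-4-methoxy-6-(2-oxoheptyl)benzoic acid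
Conditions: KOH (3 equiv), THF/H2O, rt; then cold 1 M KHSO4 to pH 3 at 0 °C, extract, use at once
Reagents that add atoms: water/hydroxide, O (KOH, [K+].[OH-])
Why: Saponification of the enol lactone is irreversible because the enolate becomes the ketone and the acid its carboxylate, and cold mild acidification returns the open keto acid, since recyclisation needs strong acid or dehydrating conditions.

**Step 6**
Reactants: 9 anisole
Product: 10 2-methoxybenzoic acid
Conditions: n-BuLi, TMEDA, Et2O, 0 °C to rt; then CO2 (s), –78 °C to rt; H3O+
Reagents that add atoms: carbon dioxide, O=C=O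
Why: Directed ortho-metalation of anisole by the methoxy group, followed by carboxylation of the aryllithium.

**Step 7**
Reactants: 10 2-methoxybenzoic acid; 3 hexanoyl sulfoxonium ylide
Product: 11 8-methoxy-3-pentyl-1H-isochromen-1-one
Conditions: [Cp*RhCl2]2 (2.5 mol %), AgSbF6 (10 mol %), NaOAc (30 mol %), HFIP, 60 °C
Reagents that add atoms: none
Why: Same carboxylate-directed Rh(III) C–H activation/carbene insertion/annulation as step 4, again at the single available ortho C–H.

**Step 8**
Reactants: 11 8-methoxy-3-pentyl-1H-isochromen-1-one
Product: 12 8-methoxy-3-pentyl-6-(4,4,5,5-tetramethyl-1,3,2-dioxaborolan-2-yl)-1H-isochromen-1-one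
Conditions: [Ir(OMe)(cod)]2 (1.5 mol %), dtbpy (3 mol %), B2pin2 (1.0 equiv), THF, 70 °C
Reagents that add atoms: bis(pinacolato)diboron, CC1(C)OB(OC1(C)C)B1OC(C)(C)C(C)(C)O1
Why: Ir-catalysed, sterically controlled aromatic C–H borylation: C6–H is the only C–H without an ortho substituent (C5 is next to the ring fusion, C7 next to OMe, C4 is a flanked vinyl C–H), and it is the carbon para to the acyl-bearing carbon where the depside oxygen is needed.

**Step 9**
Reactants: 12 6-boryl isocoumarin
Product: 13 methyl 2-methoxy-6-(2-oxoheptyl)-4-(4,4,5,5-tetramethyl-1,3,2-dioxaborolan-2-yl)benzoate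
Conditions: K2CO3 (1.2 equiv), MeOH, 0 °C to rt, short reaction time; AcOH quench at 0 °C
Reagents that add atoms: methanol, CO
Why: Base-catalysed methanolysis (transesterification) of the enol lactone, driven by enol-to-ketone tautomerisation; low temperature avoids intramolecular Claisen cyclisation to a naphthalenediol and keeps the Bpin intact.

**Step 10**
Reactants: 8 2-hydroxy-4-methoxy-6-(2-oxoheptyl)benzoic acid (1.0 equiv); 13 aryl boronate (1.3–1.5 equiv)
Product: 14 gustastatin, 4-(methoxycarbonyl)-3-methoxy-5-(2-oxoheptyl)phenyl 2-hydroxy-4-methoxy-6-(2-oxoheptyl)benzoate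
Conditions: Cu(OTf)2 (20–30 mol %), urea (1 equiv), B(OH)3 (2 equiv), 4 Å MS, EtOAc/MeCN, dry air (1 atm), 45 °C
Reagents that add atoms: none
Why: Proposed new method: a Cu(II)/O2 Chan–Lam-type acyloxylation in which the free, chelated 6-substituted salicylic acid 8 is the O-nucleophile and the aryl–Bpin 13 the aryl donor, so the depside is closed at the C(aryl)–O bond; only the carboxylate (pKa about 3) is ionised under urea buffering while the hydrogen-bonded 2-OH (pKa about 13) is not, the carboxylate binds Cu(II), boric acid scavenges pinacol so the unhindered aryl transfers from B to Cu, disproportionation gives ArCu(III)(O2CAr') and C–O reductive elimination releases the ester with Cu(I) reoxidised by O2; because the acyl carbon is never activated and no strong base is present, the ketone enol has no chance to lactonise to isocoumarin 7; the closest known reaction type is Chan–Lam O-arylation of simple carboxylic acids with arylboronic acids (and Chan–Lam N/O-arylation of ArBpin with boric acid), which to my knowledge has not been shown for free salicylic acids, ArBpin partners or depsides.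

## Compound list

1 | hexanoyl chloride | CCCCCC(=O)Cl | starting material
2 | trimethylsulfoxonium iodide | C[S+](C)(C)=O.[I-] | starting material
3 | 1-[dimethyl(oxo)-λ6-sulfanylidene]heptan-2-one | CCCCCC(=O)C=S(C)(C)=O | intermediate
4 | resorcinol | Oc1cccc(O)c1 | starting material
5 | 2,4-dihydroxybenzoic acid | OC(=O)c1ccc(O)cc1O | intermediate
6 | 2-hydroxy-4-methoxybenzoic acid | COc1ccc(C(=O)O)c(O)c1 | intermediate
7 | 8-hydroxy-6-methoxy-3-pentyl-1H-isochromen-1-one | CCCCCC1=Cc2cc(OC)cc(O)c2C(=O)O1 | intermediate
8 | 2-hydroxy-4-methoxy-6-(2-oxoheptyl)benzoic acid | CCCCCC(=O)Cc1cc(OC)cc(O)c1C(=O)O | intermediate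
9 | anisole | COc1ccccc1 | starting material
10 | 2-methoxybenzoic acid | COc1ccccc1C(=O)O | intermediate
11 | 8-methoxy-3-pentyl-1H-isochromen-1-one | CCCCCC1=Cc2cccc(OC)c2C(=O)O1 | intermediate
12 | 8-methoxy-3-pentyl-6-(pinacolboryl)-1H-isochromen-1-one | CCCCCC1=Cc2cc(B3OC(C)(C)C(C)(C)O3)cc(OC)c2C(=O)O1 | intermediate
13 | methyl 2-methoxy-6-(2-oxoheptyl)-4-(pinacolboryl)benzoate | CCCCCC(=O)Cc1cc(B2OC(C)(C)C(C)(C)O2)cc(OC)c1C(=O)OC | intermediate
14 | gustastatin | CCCCCC(=O)Cc1cc(OC)cc(O)c1C(=O)Oc1cc(CC(=O)CCCCC)c(C(=O)OC)c(OC)c1 | target

## Summary

**Total step count:** 10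

**Longest linear sequence:** 5 steps (4 → 5 → 6 → 7 → 8 → 14, or equally 9 → 10 → 11 → 12 → 13 → 14)

**Three steps most likely to fail**

1. **Step 10 (proposed new Cu acyloxylation).** Risks are sluggish ArBpin transfer, competing phenol O-arylation, Cu/O2 oxidation α to the ketones, and lactonisation of the product to 7 plus the phenol. Fallback with known chemistry: oxidise 13 to the phenol (NaBO3), mask both ketones as 1,3-dioxolanes, and make the ester from the acyl side by classical TFAA- or carbodiimide/DMAP-mediated acylation of the phenol, then hydrolyse the ketals with PPTS in wet acetone.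
2. **Step 4 (Rh annulation on a free salicylic acid).** The free 2-OH and the acidic substrate may divert the ylide to O–H insertion or acyloxy-ketone formation. Fallback: permethylate and saponify 5 to 2,4-dimethoxybenzoic acid, annulate that, then unveil the 8-OH by chelation-controlled BCl3 demethylation of the peri methoxy group of the 6,8-dimethoxyisocoumarin.
3. **Step 8 (Ir C–H borylation).** Borylation at C5 or C4, or Ir/HBpin attack on the enol-lactone alkene, would erode the yield. Fallback: carry the handle from the start, going from 3-bromophenol (8 heavy atoms) by Kolbe–Schmitt carboxylation and methylation to 4-bromo-2-methoxybenzoic acid, then the same Rh annulation and a Pd-catalysed Miyaura borylation of the 6-bromoisocoumarin.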